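**Retrosynthetic overview**
- The target comes from its 7-O-benzyl ether. The 8-OMe is made by O-methylation of an 8-OH, which is introduced by para-hydroxylation (persulfate) of a 7-benzyloxy-5-hydroxyflavone; the free 5-OH directs to C8.
- The 7-benzyloxy-5-hydroxyflavone comes from the 5,7-bis(benzyloxy)flavone by chelation-controlled removal of the 5-O-benzyl group.
- Ring C (the pyranone) is disconnected at O1–C2 to a 2'-hydroxychalcone (oxidative cyclisation).
- The chalcone Cα–Cβ bond is disconnected by a Claisen–Schmidt aldol condensation into 2'-hydroxy-4',6'-bis(benzyloxy)acetophenone (from phloroacetophenone) and 3,4,5-trimethoxybenzaldehyde.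
- Ring order: rings A and B are bought as arenes; ring C is the only ring formed (step 3); the C8 oxygen is installed on the finished flavone.

Assumption: the target is achiral (no stereocentre or axis), so no stereocontrol is needed; the only stereo-element in the route is the E-alkene of the chalcone, which is erased on cyclisation.

**Step 1**
Reactants: 1 2',4',6'-trihydroxyacetophenone (phloroacetophenone, dried)
Product: 2 2'-hydroxy-4',6'-bis(benzyloxy)acetophenone
Conditions: BnBr (2.1 equiv), K2CO3 (2.2 equiv), DMF, 0 °C to rt, 16 h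
Reagents that add atoms: benzyl bromide, BrCc1ccccc1
Why: Williamson ether synthesis in which the 4-OH and one ortho-OH are alkylated, while the last ortho-OH is hydrogen-bonded to the ketone and stays free with two equivalents of halide.

**Step 2**
Reactants: 2 2'-hydroxy-4',6'-bis(benzyloxy)acetophenone; 3 3,4,5-trimethoxybenzaldehyde
Product: 5 (E)-1-[2,4-bis(benzyloxy)-6-hydroxyphenyl]-3-(3,4,5-trimethoxyphenyl)prop-2-en-1-one, via aldol adduct 4 (not isolated)
Conditions: KOH (50% aq., 10 equiv), EtOH–THF, rt, 48 h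
Reagents that add atoms: none
Why: Claisen–Schmidt crossed aldol condensation in which only the methyl ketone can enolise and only the aldehyde can accept, and E1cB dehydration of the racemic β-hydroxy ketone gives the conjugated E-enone (no stereocentre remains).

**Step 3**
Reactants: 5 (E)-chalcone
Product: 7 5,7-bis(benzyloxy)-2-(3,4,5-trimethoxyphenyl)-4H-chromen-4-one, via flavanone 6 (not isolated)
Conditions: I2 (10 mol %), DMSO, 130 °C, 3 h
Reagents that add atoms: none
Why: Iodine/DMSO oxidative cyclisation, in which oxa-Michael closure of the 2'-phenol gives the racemic flavanone and iodine-mediated dehydrogenation (DMSO as terminal oxidant) gives the flavone, removing the transient stereocentre; benzyl and methyl ethers are inert.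

**Step 4**
Reactants: 7 5,7-bis(benzyloxy)-2-(3,4,5-trimethoxyphenyl)-4H-chromen-4-one
Product: 9 7-(benzyloxy)-5-hydroxy-2-(3,4,5-trimethoxyphenyl)-4H-chromen-4-one, via dichloroboryl chelate 8 (not isolated)
Conditions: BCl3 (1.1 equiv, 1 M in CH2Cl2), CH2Cl2, −78 °C, 1 h; then H2O, 0 °C
Reagents that add atoms: none
Why: Chelation-controlled Lewis-acid ether cleavage, in which BCl3 binds the C4 carbonyl and the peri 5-oxygen so that only the 5-O-benzyl group is cleaved at −78 °C, leaving the 7-benzyl and the non-chelated methyl ethers.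

**Step 5**
Reactants: 9 7-(benzyloxy)-5-hydroxy-2-(3,4,5-trimethoxyphenyl)-4H-chromen-4-one
Product: 11 7-(benzyloxy)-5,8-dihydroxy-2-(3,4,5-trimethoxyphenyl)-4H-chromen-4-one, via potassium 8-sulfate 10 (not isolated)
Conditions: K2S2O8 (1.2 equiv, added over 3 h), aq. KOH (6 equiv), pyridine, 15–20 °C, 24 h; acidify to pH 4 and filter off unchanged 9 (recycled); filtrate + conc. HCl, 85 °C, 30 min, N2
Reagents that add atoms: potassium peroxodisulfate, [K+].[K+].[O-]S(=O)(=O)OOS(=O)(=O)[O-]
Why: Elbs persulfate oxidation, in which the 5-phenoxide attacks the peroxide oxygen through its para carbon (C8) to give the aryl sulfate, and acid hydrolysis of the sulfate frees the 5,8-quinol without touching the benzyl ether.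

**Step 6**
Reactants: 11 7-(benzyloxy)-5,8-dihydroxy-2-(3,4,5-trimethoxyphenyl)-4H-chromen-4-one
Product: 12 7-(benzyloxy)-5-hydroxy-8-methoxy-2-(3,4,5-trimethoxyphenyl)-4H-chromen-4-one
Conditions: MeI (1.1 equiv), K2CO3 (1.2 equiv), degassed acetone, reflux, N2, 4 h
Reagents that add atoms: iodomethane, CI
Why: Selective Williamson O-methylation, in which the 5-OH is hydrogen-bonded to the C4 carbonyl and poorly nucleophilic, so one equivalent of MeI methylates only the free 8-OH.

**Step 7**
Reactants: 12 7-(benzyloxy)-5-hydroxy-8-methoxy-2-(3,4,5-trimethoxyphenyl)-4H-chromen-4-one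
Product: 13 5,7-dihydroxy-8-methoxy-2-(3,4,5-trimethoxyphenyl)-4H-chromen-4-one (3',4',5'-trimethoxywogonin)
Conditions: H2 (1 atm), 10% Pd/C, THF–MeOH, rt, 3 h
Reagents that add atoms: none
Why: Catalytic hydrogenolysis of the aryl benzyl ether under neutral conditions, which leaves the flavone enone and the aryl methyl ethers untouched and avoids acid-induced Wessely–Moser isomerisation.

**Compound list**
1 | 2',4',6'-trihydroxyacetophenone | CC(=O)c1c(O)cc(O)cc1O | starting material
2 | 2'-hydroxy-4',6'-bis(benzyloxy)acetophenone | CC(=O)c1c(O)cc(OCc2ccccc2)cc1OCc1ccccc1 | intermediate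
3 | 3,4,5-trimethoxybenzaldehyde | COc1cc(C=O)cc(OC)c1OC | starting material
4 | 1-[2,4-bis(benzyloxy)-6-hydroxyphenyl]-3-hydroxy-3-(3,4,5-trimethoxyphenyl)propan-1-one (racemic aldol adduct, not isolated) | O=C(CC(O)c1cc(OC)c(OC)c(OC)c1)c1c(O)cc(OCc2ccccc2)cc1OCc1ccccc1 | intermediate
5 | (E)-1-[2,4-bis(benzyloxy)-6-hydroxyphenyl]-3-(3,4,5-trimethoxyphenyl)prop-2-en-1-one | O=C(/C=C/c1cc(OC)c(OC)c(OC)c1)c1c(O)cc(OCc2ccccc2)cc1OCc1ccccc1 | intermediate
6 | 5,7-bis(benzyloxy)-2-(3,4,5-trimethoxyphenyl)chroman-4-one (racemic flavanone, not isolated) | O=C1CC(c2cc(OC)c(OC)c(OC)c2)Oc2cc(OCc3ccccc3)cc(OCc3ccccc3)c21 | intermediate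
7 | 5,7-bis(benzyloxy)-2-(3,4,5-trimethoxyphenyl)-4H-chromen-4-one | COc1cc(-c2cc(=O)c3c(OCc4ccccc4)cc(OCc4ccccc4)cc3o2)cc(OC)c1OC | intermediate
8 | 7-(benzyloxy)-5-(dichloroboryloxy)-2-(3,4,5-trimethoxyphenyl)-4H-chromen-4-one (boron chelated to C4=O, not isolated) | COc1cc(-c2cc(=O)c3c(OB(Cl)Cl)cc(OCc4ccccc4)cc3o2)cc(OC)c1OC | intermediate
9 | 7-(benzyloxy)-5-hydroxy-2-(3,4,5-trimethoxyphenyl)-4H-chromen-4-one | COc1cc(-c2cc(=O)c3c(O)cc(OCc4ccccc4)cc3o2)cc(OC)c1OC | intermediate
10 | potassium 7-(benzyloxy)-5-hydroxy-4-oxo-2-(3,4,5-trimethoxyphenyl)-4H-chromen-8-yl sulfate (not isolated) | COc1cc(-c2cc(=O)c3c(O)cc(OCc4ccccc4)c(OS(=O)(=O)[O-])c3o2)cc(OC)c1OC.[K+] | intermediate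
11 | 7-(benzyloxy)-5,8-dihydroxy-2-(3,4,5-trimethoxyphenyl)-4H-chromen-4-one | COc1cc(-c2cc(=O)c3c(O)cc(OCc4ccccc4)c(O)c3o2)cc(OC)c1OC | intermediate
12 | 7-(benzyloxy)-5-hydroxy-8-methoxy-2-(3,4,5-trimethoxyphenyl)-4H-chromen-4-one | COc1cc(-c2cc(=O)c3c(O)cc(OCc4ccccc4)c(OC)c3o2)cc(OC)c1OC | intermediate
13 | 5,7-dihydroxy-8-methoxy-2-(3,4,5-trimethoxyphenyl)-4H-chromen-4-one (3',4',5'-trimethoxywogonin) | COc1cc(-c2cc(=O)c3c(O)cc(O)c(OC)c3o2)cc(OC)c1OC | target

**Totals**
Total step count: 7. Longest linear sequence: 7 steps (1 to 13); aldehyde 3 enters at step 2.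

**Steps most likely to fail, with fallbacks**

Step 5 (persulfate hydroxylation) is the weakest step. Conversion is typically low, much of 9 is recovered, and the quinol 11 is air-sensitive. The fallback sets out from 7 and installs the C8 oxygen by halogenation and C–O coupling instead. NBS (1.05 equiv, DMF, 0 °C to rt) brominates ring A at C8 to give 5,7-bis(benzyloxy)-8-bromo-2-(3,4,5-trimethoxyphenyl)-4H-chromen-4-one F2. The C8 position should be confirmed by NOE: the remaining H6 must show contacts to both benzylic CH2 groups. Copper-catalysed Ullmann-type methoxylation (NaOMe, CuBr 20 mol %, DMF–MeOH, 110 °C) then gives 5,7-bis(benzyloxy)-8-methoxy-2-(3,4,5-trimethoxyphenyl)-4H-chromen-4-one F3. Hydrogenolysis of both benzyl ethers (H2, 10% Pd/C, THF–MeOH, rt) comes back to the route at 13.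

Step 4 (selective 5-O-debenzylation) may also cleave some of the 7-benzyl ether or give C-benzylated by-products. The fallback sets out from 7 and removes both benzyl groups by hydrogenolysis (H2, 10% Pd/C, THF–MeOH, rt) to give 5,7-dihydroxy-2-(3,4,5-trimethoxyphenyl)-4H-chromen-4-one F1. Only the 7-benzyl group is then put back (BnBr 1.05 equiv, K2CO3, acetone, reflux), because the chelated 5-OH does not alkylate under these conditions. This comes back to the route at 9.

Step 6 (selective 8-O-methylation) can over-methylate, or lose 11 by oxidation to the 5,8-quinone. The fallback sets out from 11 and methylates both hydroxyls (MeI 3 equiv, K2CO3, DMF, 50 °C, N2) to give 7-(benzyloxy)-5,8-dimethoxy-2-(3,4,5-trimethoxyphenyl)-4H-chromen-4-one F4. BCl3 (3 equiv, CH2Cl2, −78 to 0 °C, then H2O) then cleaves the carbonyl-chelated 5-methyl ether and the 7-benzyl ether. The non-chelated 8-OMe and ring B methyl ethers should survive at this temperature. This comes back to the route at 13.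

**Further compounds**
F1 | step 4 | 5,7-dihydroxy-2-(3,4,5-trimethoxyphenyl)-4H-chromen-4-one | COc1cc(-c2cc(=O)c3c(O)cc(O)cc3o2)cc(OC)c1OC
F2 | step 5 | 5,7-bis(benzyloxy)-8-bromo-2-(3,4,5-trimethoxyphenyl)-4H-chromen-4-one | COc1cc(-c2cc(=O)c3c(OCc4ccccc4)cc(OCc4ccccc4)c(Br)c3o2)cc(OC)c1OC
F3 | step 5 | 5,7-bis(benzyloxy)-8-methoxy-2-(3,4,5-trimethoxyphenyl)-4H-chromen-4-one | COc1cc(-c2cc(=O)c3c(OCc4ccccc4)cc(OCc4ccccc4)c(OC)c3o2)cc(OC)c1OC
F4 | step 6 | 7-(benzyloxy)-5,8-dimethoxy-2-(3,4,5-trimethoxyphenyl)-4H-chromen-4-one | COc1cc(-c2cc(=O)c3c(OC)cc(OCc4ccccc4)c(OC)c3o2)cc(OC)c1OC
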